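**Retrosynthetic overview**

1. Numbering: C1 ketone, C2=C3 furanone alkene, C4=C5 (Z, C15 hydroxymethyl on C4), C6 lactone carbinol, C7, C8 crotonate carbinol, C9, C10 quaternary (C14 methyl), C11=C13, C12 lactone carbonyl. The strategy rests on C6 being an allylic carbinol on the Z C4=C5 alkene that hangs on C3 of the furanone ring (O–C3=C2–C1(=O)–C10), so the C5–C6 bond that closes the ten-membered carbocycle C1–C10 can come from a C5 vinyl iodide and a C6 aldehyde.
2. End game: C15 desilylation, C8 crotonylation, C11 methylenation and closure of the lactone ring (C6–O–C12) on the macrocyclic C6 alcohol.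
3. Key disconnection: C5–C6, by cathodic chromium/nickel-catalysed vinyl iodide–aldehyde coupling of a seco-aldehyde that already carries the furanone.
4. Seco-aldehyde: C7–C8 by Evans syn-aldol of a tert-butyl succinate imide with the furanone acetaldehyde, then imide to aldehyde.
5. Furanone: C2–C3 aldol of an α-silyloxy methyl ketone (C10 from (S)-lactic acid by Seebach alkylation) with a (Z)-β-iodoenal (from methyl propiolate), oxidation and acid cyclodehydration. Ring order: furanone, then ten-membered carbocycle, then lactone.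

Key step: step 19

Remark: C12 is carried as a tert-butyl ester (it cannot lactonize onto the C8 or C6 oxygen before this is wanted and resists LiBH4) and C15 as a tert-butyldiphenylsilyl (TBDPS) ether (it survives the acidic steps); C8 is a triethylsilyl (TES) ether.

**Route**

Step 1
Reactants: 1 (S)-lactic acid
Product: 2 (2S,5S)-2-tert-butyl-5-methyl-1,3-dioxolan-4-one
Conditions: pivalaldehyde, TsOH·H2O (cat.), H2SO4 (cat.), pentane, reflux (Dean–Stark); crystallization at −78 °C
Reagents that add atoms: pivalaldehyde, CC(C)(C)C=O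
Why: Acid-catalysed acetalization of the α-hydroxy acid under water removal should give mainly the cis dioxolanone, purified by crystallization, so that the lactic acid stereocentre is stored in the acetal carbon (first stage of self-regeneration of stereocentres).

Step 2
Reactants: 2 (2S,5S)-2-tert-butyl-5-methyl-1,3-dioxolan-4-one
Product: 4 (2S,5R)-2-tert-butyl-5-methyl-5-(prop-2-enyl)-1,3-dioxolan-4-one, via lithium enolate 3 (not isolated)
Conditions: LiN(iPr)2, THF, −78 °C; allyl bromide, −78 to −30 °C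
Reagents that add atoms: allyl bromide, C=CCBr
Why: Seebach alkylation, in which allyl bromide attacks enolate 3 on the face opposite the tert-butyl group, so allyl takes the place of the former C–H bond and the quaternary centre that becomes C10 is set as R.

Step 3
Reactants: 4 (2S,5R)-2-tert-butyl-5-methyl-5-(prop-2-enyl)-1,3-dioxolan-4-one
Product: 5 (2R)-2-hydroxy-N-methoxy-N,2-dimethylpent-4-enamide
Conditions: MeNH(OMe)·HCl, iPrMgCl, THF, −20 to 0 °C
Reagents that add atoms: N,O-dimethylhydroxylamine hydrochloride, CNOC.Cl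
Why: Weinreb amide formation by attack of the magnesium amide on the activated acylal carbonyl, the released hemiacetal collapsing to pivalaldehyde, with no change at the quaternary centre.

Step 4
Reactants: 5 (2R)-2-hydroxy-N-methoxy-N,2-dimethylpent-4-enamide
Product: 6 (2R)-N-methoxy-N,2-dimethyl-2-(trimethylsilyloxy)pent-4-enamide
Conditions: Me3SiCl, imidazole, DMF, rt
Reagents that add atoms: chlorotrimethylsilane, C[Si](C)(C)Cl
Why: Silylation of the tertiary alcohol so that the later enolate chemistry meets no free hydroxyl, the trimethylsilyl ether being chosen because the acid of step 12 removes it.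

Step 5
Reactants: 6 (2R)-N-methoxy-N,2-dimethyl-2-(trimethylsilyloxy)pent-4-enamide
Product: 7 (3R)-3-methyl-3-(trimethylsilyloxy)hex-5-en-2-one
Conditions: MeMgBr, THF, 0 °C; aq. NH4Cl
Reagents that add atoms: methylmagnesium bromide, C[Mg]Br
Why: Grignard addition to the Weinreb amide stops at the chelated tetrahedral intermediate and should give the methyl ketone (C1 carbonyl, C2 as its methyl) on work-up.

Step 6
Reactants: 8 methyl propiolate
Product: 10 methyl (2Z)-2-(hydroxymethyl)-3-iodoprop-2-enoate, via iodomagnesium allenolate 9 (not isolated)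
Conditions: MgI2, CH2O (gas from cracked paraformaldehyde), CH2Cl2, 0 °C; H2O
Reagents that add atoms: magnesium iodide, [Mg+2].[I-].[I-]; formaldehyde, C=O
Why: Iodide-mediated Morita–Baylis–Hillman-type reaction (β-iodo aldol), in which conjugate addition of iodide gives allenolate 9 and formaldehyde then enters anti to iodine, so iodine ends cis to the ester (Z), the geometry needed between C3 and C5–I.

Step 7
Reactants: 10 methyl (2Z)-2-(hydroxymethyl)-3-iodoprop-2-enoate
Product: 11 methyl (2Z)-2-[(tert-butyldiphenylsilyloxy)methyl]-3-iodoprop-2-enoate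
Conditions: TBDPSCl, imidazole, CH2Cl2, 0 °C
Reagents that add atoms: tert-butyl(chloro)diphenylsilane, CC(C)(C)[Si](Cl)(c1ccccc1)c1ccccc1
Why: Silylation of the primary alcohol before the ester is reduced keeps the two CH2O arms on C4 different, which is what carries the alkene geometry forward.

Step 8
Reactants: 11 methyl (2Z)-2-[(tert-butyldiphenylsilyloxy)methyl]-3-iodoprop-2-enoate
Product: 12 (2E)-2-[(tert-butyldiphenylsilyloxy)methyl]-3-iodoprop-2-en-1-ol
Conditions: iBu2AlH, CH2Cl2, −78 °C; aq. potassium sodium tartrate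
Reagents that add atoms: none
Why: 1,2-Reduction of the unsaturated ester to the allylic alcohol with an aluminium hydride at low temperature, which should leave the vinyl iodide and its geometry untouched (the descriptor changes only by priority).

Step 9
Reactants: 12 (2E)-2-[(tert-butyldiphenylsilyloxy)methyl]-3-iodoprop-2-en-1-ol
Product: 13 (2Z)-2-[(tert-butyldiphenylsilyloxy)methyl]-3-iodoprop-2-enal
Conditions: MnO2, CH2Cl2, rt
Reagents that add atoms: none
Why: Allylic alcohol oxidation with MnO2 under neutral heterogeneous conditions should give the enal without alkene isomerization.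

Step 10
Reactants: 7 (3R)-3-methyl-3-(trimethylsilyloxy)hex-5-en-2-one; 13 (2Z)-2-[(tert-butyldiphenylsilyloxy)methyl]-3-iodoprop-2-enal
Product: 15 (1Z,6R)-2-[(tert-butyldiphenylsilyloxy)methyl]-3-hydroxy-1-iodo-6-methyl-6-(trimethylsilyloxy)nona-1,8-dien-5-one (C3 epimers), via lithium enolate 14 (not isolated)
Conditions: LiN(iPr)2, THF, −78 °C; 13, −78 °C; aq. NH4Cl
Reagents that add atoms: none
Why: Kinetic lithium enolate aldol addition, the methyl group being the only enolizable position of 7 and the non-enolizable enal taking the enolate 1,2 to form C2–C3, while the new carbinol centre is erased in step 11.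

Step 11
Reactants: 15 aldol adduct (C3 epimers)
Product: 16 (1Z,6R)-2-[(tert-butyldiphenylsilyloxy)methyl]-1-iodo-6-methyl-6-(trimethylsilyloxy)nona-1,8-diene-3,5-dione
Conditions: Dess–Martin periodinane, NaHCO3, CH2Cl2, 0 °C to rt
Reagents that add atoms: none
Why: Dess–Martin oxidation of the β-hydroxy ketone to the 1,3-diketone under buffered conditions that keep the trimethylsilyl ether.

Step 12
Reactants: 16 1,3-diketone
Product: 18 (2R)-5-[(1Z)-3-(tert-butyldiphenylsilyloxy)-1-iodoprop-1-en-2-yl]-2-methyl-2-(prop-2-enyl)furan-3(2H)-one, via hydroxy diketone 17 (not isolated)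
Conditions: TsOH·H2O (0.2 equiv), THF/H2O, rt to 40 °C
Reagents that add atoms: none
Why: Acid removes the tertiary trimethylsilyl ether and the freed hydroxyl adds to the C3 carbonyl and dehydrates (cyclodehydration of an α'-hydroxy 1,3-diketone), closing the furanone ring without touching C10 or the TBDPS ether.

Step 13
Reactants: 18 allyl furanone
Product: 20 2-[(2R)-5-[(1Z)-3-(tert-butyldiphenylsilyloxy)-1-iodoprop-1-en-2-yl]-2-methyl-3-oxo-2,3-dihydrofuran-2-yl]acetaldehyde, via vicinal diol 19 (not isolated)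
Conditions: OsO4 (2 mol%), NaIO4, 2,6-lutidine, dioxane/H2O, rt
Reagents that add atoms: osmium tetroxide, O=[Os](=O)(=O)=O; sodium periodate, [Na+].[O-]I(=O)(=O)=O
Why: Lemieux–Johnson oxidation, in which OsO4 should dihydroxylate the isolated monosubstituted alkene faster than the two electron-poor conjugated alkenes and periodate cleaves the diol to the C8 aldehyde.

Step 14
Reactants: 21 (4S)-4-benzyl-1,3-oxazolidin-2-one; 22 4-tert-butoxy-4-oxobutanoic acid (mono-tert-butyl succinate)
Product: 24 tert-butyl 4-[(4S)-4-benzyl-2-oxo-1,3-oxazolidin-3-yl]-4-oxobutanoate, via mixed pivalic anhydride 23 (not isolated)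
Conditions: Me3CCOCl, Et3N, THF, −20 °C; LiCl, 21, rt
Reagents that add atoms: none
Why: N-Acylation of the oxazolidinone through a mixed pivalic anhydride (LiCl-assisted), which is attacked at the less hindered succinyl carbonyl.

Step 15
Reactants: 24 succinate imide; 20 furanone acetaldehyde
Product: 26 tert-butyl (3S,4R)-3-{[(4S)-4-benzyl-2-oxo-1,3-oxazolidin-3-yl]carbonyl}-4-hydroxy-5-[(2R)-5-[(1Z)-3-(tert-butyldiphenylsilyloxy)-1-iodoprop-1-en-2-yl]-2-methyl-3-oxo-2,3-dihydrofuran-2-yl]pentanoate, via boron enolate 25 (not isolated)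
Conditions: Bu2BOTf, iPr2NEt, CH2Cl2, −78 to 0 °C; 20, −78 to −20 °C; pH 7 buffer, MeOH
Reagents that add atoms: none
Why: Evans syn-aldol reaction, in which the Z boron enolate 25 reacts through a chair Zimmerman–Traxler transition state on the face away from the benzyl group and so sets C7 (S) and C8 (R), while the tert-butyl ester should not lactonize with the aldolate and the non-oxidative work-up spares the iodo-dienone.

Step 16
Reactants: 26 syn-aldol adduct
Product: 27 C8 triethylsilyl ether of 26 (tert-butyl (3S,4R)-3-{[(4S)-4-benzyl-2-oxo-1,3-oxazolidin-3-yl]carbonyl}-4-(triethylsilyloxy)-5-[furanonyl]pentanoate)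
Conditions: Et3SiOTf, 2,6-lutidine, CH2Cl2, −78 °C
Reagents that add atoms: triethylsilyl triflate, CC[Si](CC)(CC)OS(=O)(=O)C(F)(F)F
Why: Silylation of the secondary aldol hydroxyl with a silyl triflate and a hindered base at low temperature, which should be much faster than any attack on the tert-butyl ester and avoids nucleophilic amines near the iodo-dienone.

Step 17
Reactants: 27 silylated imide
Product: 28 tert-butyl (3R,4R)-3-(hydroxymethyl)-4-(triethylsilyloxy)-5-[(2R)-5-[(1Z)-3-(tert-butyldiphenylsilyloxy)-1-iodoprop-1-en-2-yl]-2-methyl-3-oxo-2,3-dihydrofuran-2-yl]pentanoate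
Conditions: LiBH4, MeOH (1 equiv), THF, 0 °C
Reagents that add atoms: none
Why: Reductive removal of the auxiliary, LiBH4 being expected to reduce the activated exocyclic imide carbonyl faster than the hindered vinylogous-ester carbonyl of the furanone or the tert-butyl ester, and the γ-hydroxy tert-butyl ester not lactonizing (C7 keeps its arrangement; the letter changes by priority).

Step 18
Reactants: 28 primary alcohol
Product: 29 tert-butyl (3S,4R)-3-formyl-4-(triethylsilyloxy)-5-[(2R)-5-[(1Z)-3-(tert-butyldiphenylsilyloxy)-1-iodoprop-1-en-2-yl]-2-methyl-3-oxo-2,3-dihydrofuran-2-yl]pentanoate (C6 aldehyde with C5 vinyl iodide)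
Conditions: Dess–Martin periodinane, NaHCO3, CH2Cl2, 0 °C
Reagents that add atoms: none
Why: Dess–Martin oxidation of the primary alcohol under buffered conditions that should not epimerize the α-branched aldehyde, which is used at once.

Step 19
Reactants: 29 seco-aldehyde with (Z)-C5 vinyl iodide
Product: 31 (6S,7R,8R,10R)-configured furanone-bridged ten-membered C6 allylic alcohol with C15 OTBDPS and C8 OTES and CH2CO2tBu on C7 (C7 arranged as in the target), via trimethylsilyl ether 30 (not isolated)
Conditions: CrCl2 (20 mol%), NiCl2 (5 mol%), Me3SiCl, LiClO4, DMF, Al anode/Pt cathode, constant current, rt, slow addition of 29 (2 mM); then aq. citric acid, THF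
Reagents that add atoms: none
Why: Divalent chromium, made and remade at the cathode, reduces NiCl2 to zerovalent nickel, which inserts into the C5–I bond; the vinylnickel passes the C5 vinyl group to trivalent chromium, the vinylchromium adds to the C6 aldehyde, and Me3SiCl turns the chromium alkoxide into silyl ether 30 and frees trivalent chromium for reduction, so chromium stays catalytic, and acid work-up then gives 31. The closest known reaction types are the electrochemical chromium-catalysed Nozaki–Hiyama–Kishi coupling of alkenyl iodides with aldehydes and the stoichiometric Nozaki–Hiyama–Kishi closure of nine- and ten-membered rings. The ten-membered carbocycle C1–C10 is closed by 10-exo-trig attack of C5 on the C6 carbonyl (9-exo-trig if counted through the furanone oxygen), and because the furanone and the Z alkene are already in place only the C6–C9 segment has to fold. The new C6 centre should follow a Felkin–Anh approach on the C7-branched aldehyde, C5 entering anti to the C8 branch with the carbonyl oxygen beside the CH2CO2tBu arm, which gives the 6S alcohol (oxygen syn to C11) needed for the trans lactone. The step needs addition to the aldehyde and not to the furanone ketone or the ester, which the carbonyl preference and low basicity of organochromium reagents should secure, retention of the Z geometry, which the configurationally stable vinylchromium secures, and ring closure over oligomerization, which slow addition at high dilution secures.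

Step 20
Reactants: 31 macrocyclic C6 alcohol
Product: 34 (6S,7R,8R,10R)-6,12-lactone (trans-fused) with C8 OTES and C15 OTBDPS, via bis-silyl derivative 32 (not isolated), via hydroxy acid 33 (not isolated)
Conditions: Me3SiOTf, 2,6-lutidine, CH2Cl2, 0 °C to rt; aq. citric acid, THF, rt
Reagents that add atoms: none
Why: Silyl triflate-mediated cleavage of the tert-butyl ester (loss of isobutene) under conditions that keep TES and TBDPS ethers, then hydrolysis of the two trimethylsilyl groups and γ-lactonization of the hydroxy acid by acyl substitution with retention at C6, the C8 oxygen staying silylated so that only the C6 oxygen can close the ring.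

Step 21
Reactants: 34 lactone
Product: 36 C11 (dimethylamino)methyl lactone (C11 epimers), via lithium enolate 35 (not isolated)
Conditions: LiN(iPr)2, THF, −78 °C; CH2=NMe2+ I−, −78 to 0 °C
Reagents that add atoms: Eschenmoser's salt (N,N-dimethylmethyleneiminium iodide), C=[N+](C)C.[I-]
Why: Mannich reaction of the lactone lithium enolate with the preformed iminium salt (first half of the Eschenmoser methylenation), C11 being the only enolizable position because C10 is quaternary and the furanone has no sp3 α-hydrogen.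

Step 22
Reactants: 36 Mannich base
Product: 38 (6S,7R,8R,10R)-α-methylene lactone (C11=C13) with C8 OTES and C15 OTBDPS, via ammonium iodide 37 (not isolated)
Conditions: MeI, MeOH, rt; aq. NaHCO3, CH2Cl2, rt
Reagents that add atoms: none
Why: Exhaustive N-methylation followed by base-induced Hofmann-type β-elimination of trimethylamine from the lactone α-position should give the exocyclic C11=C13 alkene.

Step 23
Reactants: 38 silylated α-methylene lactone
Product: 39 (6S,7S,8R,10R)-C8 alcohol with C15 OTBDPS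
Conditions: PPTS, MeOH/CH2Cl2, 0 °C to rt
Reagents that add atoms: none
Why: Acid-catalysed methanolysis of the triethylsilyl ether, which is far more labile than the primary tert-butyldiphenylsilyl ether.

Step 24
Reactants: 39 C8 alcohol
Product: 40 C8 (E)-but-2-enoate of 39 (C15 OTBDPS)
Conditions: (E)-crotonic anhydride, DMAP, Et3N, CH2Cl2, 0 °C
Reagents that add atoms: (E)-crotonic anhydride, C/C=C/C(=O)OC(=O)/C=C/C
Why: DMAP-catalysed acylation of the C8 alcohol with the anhydride, which avoids the vinylketene path that isomerizes crotonyl chloride and should be fast enough at 0 °C to outrun lactone migration to the C8 oxygen.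

Step 25
Reactants: 40 silylated crotonate
Product: 41 CNP0225232.1 (target)
Conditions: HF·pyridine, pyridine, THF, 0 °C to rt
Reagents that add atoms: none
Why: Fluoride-mediated cleavage of the silyl ether under buffered conditions that should tolerate the α-methylene lactone, the crotonate and the furanone.

**Compound list**

1 | (S)-lactic acid | C[C@H](O)C(=O)O | starting material
2 | (2S,5S)-2-tert-butyl-5-methyl-1,3-dioxolan-4-one | C[C@@H]1O[C@H](C(C)(C)C)OC1=O | intermediate
3 | lithium enolate of 2 | CC1=C(O[Li])O[C@@H](C(C)(C)C)O1 | intermediate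
4 | (2S,5R)-2-tert-butyl-5-methyl-5-(prop-2-enyl)-1,3-dioxolan-4-one | C=CC[C@@]1(C)O[C@H](C(C)(C)C)OC1=O | intermediate
5 | (2R)-2-hydroxy-N-methoxy-N,2-dimethylpent-4-enamide | C=CC[C@@](C)(O)C(=O)N(C)OC | intermediate
6 | (2R)-N-methoxy-N,2-dimethyl-2-(trimethylsilyloxy)pent-4-enamide | C=CC[C@@](C)(O[Si](C)(C)C)C(=O)N(C)OC | intermediate
7 | (3R)-3-methyl-3-(trimethylsilyloxy)hex-5-en-2-one | C=CC[C@@](C)(O[Si](C)(C)C)C(C)=O | intermediate
8 | methyl propiolate | C#CC(=O)OC | starting material
9 | iodomagnesium 3-iodo-1-methoxyallenolate | COC(O[Mg]I)=C=CI | intermediate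
10 | methyl (2Z)-2-(hydroxymethyl)-3-iodoprop-2-enoate | COC(=O)/C(CO)=C\I | intermediate
11 | methyl (2Z)-2-[(tert-butyldiphenylsilyloxy)methyl]-3-iodoprop-2-enoate | COC(=O)/C(CO[Si](c1ccccc1)(c1ccccc1)C(C)(C)C)=C\I | intermediate
12 | (2E)-2-[(tert-butyldiphenylsilyloxy)methyl]-3-iodoprop-2-en-1-ol | OC/C(CO[Si](c1ccccc1)(c1ccccc1)C(C)(C)C)=C\I | intermediate
13 | (2Z)-2-[(tert-butyldiphenylsilyloxy)methyl]-3-iodoprop-2-enal | O=C/C(CO[Si](c1ccccc1)(c1ccccc1)C(C)(C)C)=C\I | intermediate
14 | lithium enolate of 7 | C=CC[C@@](C)(O[Si](C)(C)C)C(=C)O[Li] | intermediate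
15 | (1Z,6R)-2-[(tert-butyldiphenylsilyloxy)methyl]-3-hydroxy-1-iodo-6-methyl-6-(trimethylsilyloxy)nona-1,8-dien-5-one (C3 epimers) | C=CC[C@@](C)(O[Si](C)(C)C)C(=O)CC(O)/C(CO[Si](c1ccccc1)(c1ccccc1)C(C)(C)C)=C\I | intermediate
16 | (1Z,6R)-2-[(tert-butyldiphenylsilyloxy)methyl]-1-iodo-6-methyl-6-(trimethylsilyloxy)nona-1,8-diene-3,5-dione | C=CC[C@@](C)(O[Si](C)(C)C)C(=O)CC(=O)/C(CO[Si](c1ccccc1)(c1ccccc1)C(C)(C)C)=C\I | intermediate
17 | (1Z,6R)-2-[(tert-butyldiphenylsilyloxy)methyl]-6-hydroxy-1-iodo-6-methylnona-1,8-diene-3,5-dione | C=CC[C@@](C)(O)C(=O)CC(=O)/C(CO[Si](c1ccccc1)(c1ccccc1)C(C)(C)C)=C\I | intermediate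
18 | (2R)-5-[(1Z)-3-(tert-butyldiphenylsilyloxy)-1-iodoprop-1-en-2-yl]-2-methyl-2-(prop-2-enyl)furan-3(2H)-one | C=CC[C@@]1(C)OC(=CC1=O)/C(CO[Si](c2ccccc2)(c2ccccc2)C(C)(C)C)=C\I | intermediate
19 | (2R)-2-(2,3-dihydroxypropyl) analogue of 18 (diol epimers) | OCC(O)C[C@@]1(C)OC(=CC1=O)/C(CO[Si](c2ccccc2)(c2ccccc2)C(C)(C)C)=C\I | intermediate
20 | 2-[(2R)-5-[(1Z)-3-(tert-butyldiphenylsilyloxy)-1-iodoprop-1-en-2-yl]-2-methyl-3-oxo-2,3-dihydrofuran-2-yl]acetaldehyde | O=CC[C@@]1(C)OC(=CC1=O)/C(CO[Si](c2ccccc2)(c2ccccc2)C(C)(C)C)=C\I | intermediate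
21 | (4S)-4-benzyl-1,3-oxazolidin-2-one | O=C1N[C@@H](Cc2ccccc2)CO1 | starting material
22 | 4-tert-butoxy-4-oxobutanoic acid | CC(C)(C)OC(=O)CCC(=O)O | starting material
23 | mixed pivalic anhydride of 22 | CC(C)(C)OC(=O)CCC(=O)OC(=O)C(C)(C)C | intermediate
24 | tert-butyl 4-[(4S)-4-benzyl-2-oxo-1,3-oxazolidin-3-yl]-4-oxobutanoate | CC(C)(C)OC(=O)CCC(=O)N1C(=O)OC[C@@H]1Cc1ccccc1 | intermediate
25 | (Z)-dibutylboron enolate of 24 | CCCCB(CCCC)O/C(=C\CC(=O)OC(C)(C)C)N1C(=O)OC[C@@H]1Cc1ccccc1 | intermediate
26 | Evans syn-aldol adduct (C7 S, C8 R, C10 R; C8 OH; imide at C6) | O=C([C@@H](CC(=O)OC(C)(C)C)[C@H](O)C[C@@]1(C)OC(=CC1=O)/C(CO[Si](c2ccccc2)(c2ccccc2)C(C)(C)C)=C\I)N1C(=O)OC[C@@H]1Cc1ccccc1 | intermediate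
27 | C8 triethylsilyl ether of 26 | O=C([C@@H](CC(=O)OC(C)(C)C)[C@H](O[Si](CC)(CC)CC)C[C@@]1(C)OC(=CC1=O)/C(CO[Si](c2ccccc2)(c2ccccc2)C(C)(C)C)=C\I)N1C(=O)OC[C@@H]1Cc1ccccc1 | intermediate
28 | C6 primary alcohol (tert-butyl (3R,4R)-3-(hydroxymethyl)-4-(triethylsilyloxy)-5-[furanonyl]pentanoate) | OC[C@@H](CC(=O)OC(C)(C)C)[C@H](O[Si](CC)(CC)CC)C[C@@]1(C)OC(=CC1=O)/C(CO[Si](c2ccccc2)(c2ccccc2)C(C)(C)C)=C\I | intermediate
29 | C6 aldehyde with (Z)-C5 vinyl iodide (tert-butyl (3S,4R)-3-formyl-4-(triethylsilyloxy)-5-[furanonyl]pentanoate) | O=C[C@@H](CC(=O)OC(C)(C)C)[C@H](O[Si](CC)(CC)CC)C[C@@]1(C)OC(=CC1=O)/C(CO[Si](c2ccccc2)(c2ccccc2)C(C)(C)C)=C\I | intermediate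
30 | C6 O-trimethylsilyl ether of 31 | C[Si](C)(C)O[C@H]1/C=C(/CO[Si](c3ccccc3)(c3ccccc3)C(C)(C)C)C2=CC(=O)[C@@](C)(C[C@@H](O[Si](CC)(CC)CC)[C@@H]1CC(=O)OC(C)(C)C)O2 | intermediate
31 | (6S,7R,8R,10R)-furanone-bridged ten-membered C6 allylic alcohol (4Z; C15 OTBDPS; C7 CH2CO2tBu; C8 OTES) | O[C@H]1/C=C(/CO[Si](c3ccccc3)(c3ccccc3)C(C)(C)C)C2=CC(=O)[C@@](C)(C[C@@H](O[Si](CC)(CC)CC)[C@@H]1CC(=O)OC(C)(C)C)O2 | intermediate
32 | C6 O-trimethylsilyl, C12 trimethylsilyl ester derivative of 31 | C[Si](C)(C)O[C@H]1/C=C(/CO[Si](c3ccccc3)(c3ccccc3)C(C)(C)C)C2=CC(=O)[C@@](C)(C[C@@H](O[Si](CC)(CC)CC)[C@@H]1CC(=O)O[Si](C)(C)C)O2 | intermediate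
33 | C6 hydroxy C12 acid | O[C@H]1/C=C(/CO[Si](c3ccccc3)(c3ccccc3)C(C)(C)C)C2=CC(=O)[C@@](C)(C[C@@H](O[Si](CC)(CC)CC)[C@@H]1CC(=O)O)O2 | intermediate
34 | (6S,7R,8R,10R)-6,12-lactone (C8 OTES, C15 OTBDPS) | C1C(=O)O[C@H]2/C=C(/CO[Si](c4ccccc4)(c4ccccc4)C(C)(C)C)C3=CC(=O)[C@@](C)(C[C@@H](O[Si](CC)(CC)CC)[C@H]12)O3 | intermediate
35 | lithium enolate of 34 | C1=C(O[Li])O[C@H]2/C=C(/CO[Si](c4ccccc4)(c4ccccc4)C(C)(C)C)C3=CC(=O)[C@@](C)(C[C@@H](O[Si](CC)(CC)CC)[C@H]12)O3 | intermediate
36 | C11 (dimethylamino)methyl lactone (C11 epimers) | CN(C)CC1C(=O)O[C@H]2/C=C(/CO[Si](c4ccccc4)(c4ccccc4)C(C)(C)C)C3=CC(=O)[C@@](C)(C[C@@H](O[Si](CC)(CC)CC)[C@H]12)O3 | intermediate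
37 | C11 (trimethylammonio)methyl lactone iodide | C[N+](C)(C)CC1C(=O)O[C@H]2/C=C(/CO[Si](c4ccccc4)(c4ccccc4)C(C)(C)C)C3=CC(=O)[C@@](C)(C[C@@H](O[Si](CC)(CC)CC)[C@H]12)O3.[I-] | intermediate
38 | (6S,7R,8R,10R)-α-methylene lactone (C8 OTES, C15 OTBDPS) | C=C1C(=O)O[C@H]2/C=C(/CO[Si](c4ccccc4)(c4ccccc4)C(C)(C)C)C3=CC(=O)[C@@](C)(C[C@@H](O[Si](CC)(CC)CC)[C@H]12)O3 | intermediate
39 | (6S,7S,8R,10R)-C8 alcohol (C15 OTBDPS) | C=C1C(=O)O[C@H]2/C=C(/CO[Si](c4ccccc4)(c4ccccc4)C(C)(C)C)C3=CC(=O)[C@@](C)(C[C@@H](O)[C@H]12)O3 | intermediate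
40 | (6S,7S,8R,10R)-C8 (E)-but-2-enoate (C15 OTBDPS) | C=C1C(=O)O[C@H]2/C=C(/CO[Si](c4ccccc4)(c4ccccc4)C(C)(C)C)C3=CC(=O)[C@@](C)(C[C@@H](OC(=O)/C=C/C)[C@H]12)O3 | intermediate
41 | CNP0225232.1 | C=C1C(=O)O[C@H]2/C=C(/CO)C3=CC(=O)[C@@](C)(C[C@@H](OC(=O)/C=C/C)[C@H]12)O3 | target

**Step count and risks**

Total step count: 25. Longest linear sequence: 20 steps (steps 1–5, 10–13, 15–25).

Steps most likely to fail:

Step 19. The ring closure may suffer from poor facial selectivity at C6 inside the macrocyclic transition state, so that the vinylchromium adds mainly to the other aldehyde face. The fallback keeps the C5–C6 closure and corrects C6 when the lactone is formed. It sets out from 29, whose cyclization under the same electrolysis then gives the C6 epimer of 31 F1. Me3SiOTf/2,6-lutidine converts F1 into its bis(trimethylsilyl) derivative F2, and cold buffered hydrolysis gives the C6-epimeric hydroxy acid F3, handled as its triethylammonium salt. PPh3 and diisopropyl azodicarboxylate then close the lactone by SN2 displacement of the activated C6 oxygen by the C12 carboxylate (Mitsunobu lactonization, inversion at C6). The route is rejoined at 34.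

Step 17. Hydride may lose chemoselectivity and attack the furanone C1 carbonyl or reduce the dienone in a conjugate sense while the imide is cleaved. The fallback changes the auxiliary so that a much milder hydride suffices. It sets out from 20 and 22: acid 22 is coupled (dicyclohexylcarbodiimide, DMAP) with commercial (4S)-4-benzyl-1,3-thiazolidine-2-thione to the N-acyl thiazolidinethione F4. Its chlorotitanium enolate (TiCl4, iPr2NEt, N-methylpyrrolidinone, −78 °C) should add to 20 with the same syn sense to give the thioimide aldol F5, and Et3SiOTf/2,6-lutidine gives the silyl ether F6. NaBH4 in THF/EtOH at 0 °C should cleave the activated thioimide within minutes, under conditions where vinylogous esters and tert-butyl esters are expected to be inert. The route is rejoined at 28.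

Step 13. The oxidation may lack chemoselectivity among the three alkenes, with osmylation of the iodo-diene or of the furanone C2=C3 bond. The fallback moves the cleavage to a stage with a single alkene and carries C8 as an acetal. It sets out from 7: ozonolysis (O3, CH2Cl2, −78 °C; PPh3) gives the keto aldehyde F7, and aldehyde-selective acetalization with 1,2-bis(trimethylsilyloxy)ethane and catalytic Me3SiOTf at −78 °C gives the dioxolane ketone F8. LiN(iPr)2 and then 13 give the aldol adduct F9, and Dess–Martin oxidation gives the diketone F10. TsOH·H2O in wet acetone then removes the trimethylsilyl group, closes the furanone and hydrolyses the dioxolane. The route is rejoined at 20.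

**Further compounds**

F1 | step 19 | C6 epimer of 31 | O[C@@H]1/C=C(/CO[Si](c3ccccc3)(c3ccccc3)C(C)(C)C)C2=CC(=O)[C@@](C)(C[C@@H](O[Si](CC)(CC)CC)[C@@H]1CC(=O)OC(C)(C)C)O2
F2 | step 19 | C6 O-trimethylsilyl, C12 trimethylsilyl ester derivative of F1 | C[Si](C)(C)O[C@@H]1/C=C(/CO[Si](c3ccccc3)(c3ccccc3)C(C)(C)C)C2=CC(=O)[C@@](C)(C[C@@H](O[Si](CC)(CC)CC)[C@@H]1CC(=O)O[Si](C)(C)C)O2
F3 | step 19 | C6-epimeric hydroxy acid | O[C@@H]1/C=C(/CO[Si](c3ccccc3)(c3ccccc3)C(C)(C)C)C2=CC(=O)[C@@](C)(C[C@@H](O[Si](CC)(CC)CC)[C@@H]1CC(=O)O)O2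
F4 | step 17 | tert-butyl 4-[(4S)-4-benzyl-2-thioxo-1,3-thiazolidin-3-yl]-4-oxobutanoate | CC(C)(C)OC(=O)CCC(=O)N1C(=S)SC[C@@H]1Cc1ccccc1
F5 | step 17 | thioimide syn-aldol adduct (C7 and C8 as in 26) | O=C([C@@H](CC(=O)OC(C)(C)C)[C@H](O)C[C@@]1(C)OC(=CC1=O)/C(CO[Si](c2ccccc2)(c2ccccc2)C(C)(C)C)=C\I)N1C(=S)SC[C@@H]1Cc1ccccc1
F6 | step 17 | C8 triethylsilyl ether of F5 | O=C([C@@H](CC(=O)OC(C)(C)C)[C@H](O[Si](CC)(CC)CC)C[C@@]1(C)OC(=CC1=O)/C(CO[Si](c2ccccc2)(c2ccccc2)C(C)(C)C)=C\I)N1C(=S)SC[C@@H]1Cc1ccccc1
F7 | step 13 | (3R)-3-methyl-4-oxo-3-(trimethylsilyloxy)pentanal | O=CC[C@@](C)(O[Si](C)(C)C)C(C)=O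
F8 | step 13 | (3R)-4-(1,3-dioxolan-2-yl)-3-methyl-3-(trimethylsilyloxy)butan-2-one | C1COC(O1)C[C@@](C)(O[Si](C)(C)C)C(C)=O
F9 | step 13 | aldol adduct of F8 with 13 (carbinol epimers) | C1COC(O1)C[C@@](C)(O[Si](C)(C)C)C(=O)CC(O)/C(CO[Si](c2ccccc2)(c2ccccc2)C(C)(C)C)=C\I
F10 | step 13 | 1,3-diketone from F9 | C1COC(O1)C[C@@](C)(O[Si](C)(C)C)C(=O)CC(=O)/C(CO[Si](c2ccccc2)(c2ccccc2)C(C)(C)C)=C\I
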